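## The problem

Compound 14 is a deoxybenzoin whose ring A is a hexasubstituted benzene. In chromene numbering it carries three different oxygen functions (free hydroxyl at C5, methyl ether at C7, pyran oxygen O1 on C8a) and three different carbon substituents (the 4-hydroxyphenylacetyl group at C6, the 3-methylbut-2-enyl group at C8, and C4 of the pyran on C4a). There is no stereocentre, so the task is purely regiochemical: six adjacent ring positions must each receive the right group. The 2,2-dimethyl-2H-pyran must be fused across C4a–C8a with its oxygen para to the ketone and its C4 next to the hydroxyl-bearing C5. Several groups are fragile: the chromene C3=C4 bond is an electron-rich styrene that adds acids and electrophiles, the prenyl olefin cyclises or hydrates under acid, both olefins exclude hydrogenation, and the benzylic methylene between the ketone and ring B enolises and oxidises in basic air. The three oxygens of ring A can be told apart through the ketone: the C5 hydroxyl is locked to the C6 carbonyl by a six-membered hydrogen bond, the C8a oxygen is para to the carbonyl and hence the most acidic, and the C7 oxygen is best bought already methylated. The same hydrogen bond makes the key step possible, because it favours the Kekulé structure with a C4a=C8a double bond, so a group migrating from O1 should be delivered to C4a and not to C8. C8 is then the only free position of ring A for the prenyl group.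

## Retrosynthesis

**14 to 13 (O–Si).** The target 14 is traced to its ring B silyl ether 13 by cutting only the aryl O–Si bond. A silyl ether is preferred to an alkyl ether or ester because its removal needs neither acid, hydrogen nor strong base, none of which the two olefins and the enolisable ketone would accept. The precursor is no simpler in skeleton, but its ring B phenol is masked during halogenation and cross-coupling. The forward reaction only has to leave the olefins and the benzylic methylene alone.

**13 to 11 and 12 (C8–CH2 of the prenyl group).** The bond between C8 and the prenyl methylene is cut to give aryl iodide 11 and prenylstannane 12. The neighbouring options are C-prenylation of an early phenol such as 3, or carrying the side chain through the acylation. Against these, the late cut keeps the acid-labile prenyl group out of the Lewis-acid and thermal steps and puts it on a carbon that is by then the only free one on ring A. A stannane is chosen over a boron reagent because it couples without aqueous base, which the aryl silyl ether may not survive. The precursor is simpler by five carbons and one olefin. The forward reaction must give the linear isomer at an iodide flanked by two ortho oxygens.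

**11 to 10 (C8–I).** Removing the iodine gives chromene 10. Halogenation is placed after pyran formation because before it two ring carbons of ring A are open and would compete. The forward reaction must choose the arene over the chromene double bond, ring B and the ketone alpha-carbon.

**10 to 6 (C4–C4a; the pyran ring).** The pyran is opened by cutting the C4–C4a bond and, formally, re-drawing the O1–C2 bond as the ether bond of aryl 1,1-dimethylpropargyl ether 6. In the forward direction 6 passes through allenyl dienone 7, allenylphenol 8 and quinone methide 9 to 10. Compared with an intermolecular condensation of a phenol with an unsaturated aldehyde, this cut attaches all five pyran carbons to the correct oxygen beforehand, so only the choice of ortho carbon remains. Compared with a cut at C3–C4, it needs no aldehyde on ring A. The precursor has one ring and one C–C bond fewer and is assembled by O-alkylation. The forward reaction must send the [3,3] shift to the carbon next to the chelated hydroxyl and must run under neutral conditions so that the allenylphenol closes to the pyran.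

**6 to 5, and 5 to 3 and 4 (O–Si and O–C).** Removing the ring B silyl group gives 5, and cutting the propargylic C–O bond gives triol 3 and tertiary chloride 4. The ether is made first because the hydroxyl para to the ketone is the most acidic of the three and can be addressed with one equivalent of base. The silyl group then goes onto the only remaining unchelated phenol. Both operations rely on the hydrogen bond to keep the ortho hydroxyl out of play, so ring A needs no protecting group. The forward etherification must stop at the mono-ether.

**3 to 1 and 2 (aryl–acyl).** The ketone is cut at the aryl–carbonyl bond to give 5-methoxyresorcinol 1 and 4-hydroxyphenylacetic acid 2. Introducing the ketone first, on a robust arene, lets it act as the control element for everything that follows, and the methyl ether is already in place. The forward acylation must go para to one hydroxyl (ortho to the methoxy group) and not between the two hydroxyls.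

## Roads not taken

**Alternative 1:** Ring A is cut at C7–C8 and C4a–C5 into the methyl ketone 6-methylhept-5-en-2-one A1 and the three-carbon bis-electrophile malonyl dichloride A2. Two C-acylations, at the methyl and the methylene flank of A1, would close the ring as 2-(3-methylbut-2-enyl)benzene-1,3,5-triol A3.
- Merits: two bulk chemicals, no cross-coupling, no tin, no halogenation, and the position of the prenyl group is beyond question.
- Weak points in the ring-forming step: with enolisable ketones A2 tends to acylate on oxygen as well as carbon, which leads towards lactones and away from the carbocycle. The hydrogen chloride released can add to the trisubstituted olefin.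
- Weak points after A3: its three hydroxyls (two equivalent ones flanking the prenyl group, one para to it) must become the C7 methyl ether, the pyran oxygen and the free C5 hydroxyl. After acylation at C6 both the C5 and C7 hydroxyls are ortho to the ketone, and nothing favours methylating the more hindered C7 one. A free hydroxyl ortho to a prenyl group would also close to a chroman under the Lewis acid needed to bring in 2.
- Comparison: on the prenyl question this road is better than the adopted plan, which spends two steps (11, 13) and a stoichiometric organotin on it. The adopted plan sets against that a purchased ring with the methyl ether in place (1), differentiation of the other oxygens by the hydrogen bond alone, and seven steps overall.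

**Alternative 2:** The pyran is cut at C3–C4 and O1–C2. C4 becomes the formyl carbon of the symmetric aldehyde 2,6-dihydroxy-4-methoxybenzaldehyde A4, and C2–C3 comes from (2-methylprop-1-enyl)boronic acid A5. With a secondary amine catalyst, the iminium of A4 would take up the alkenyl group from the boronate held by the ortho hydroxyl (a Petasis-type transfer). Loss of the amine gives an ortho-quinone methide, and oxa-6π closure gives 7-methoxy-2,2-dimethyl-2H-chromen-5-ol A6.
- Merits: catalytic, mild and convergent. Because A4 is symmetric there is no choice of ring carbon, so the pyran regiochemistry is fixed by symmetry, where the adopted plan relies on a hydrogen-bond bias.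
- Weak points: A6 lacks both carbon substituents of ring A and has two open positions, C6 (ortho to the hydroxyl) and C8 (para to it). The acyl group from 2 would have to be placed at C6 by Friedel–Crafts or Fries chemistry on a substrate that already contains the acid-sensitive chromene olefin, with C8 competing. The prenyl group would still have to follow. A4 is also a speciality aldehyde; formylation of 1 would be expected to favour the unsymmetrical isomer.
- Comparison: this road is better in pyran regiocontrol and in the mildness of the ring-forming step. The adopted plan sets against it that the ketone enters first on a simple arene (3), then steers both the etherification and the rearrangement, and that after ring closure only one ring position is left for the last C–C bond.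

**Alternative 3:** Ring A is cut at C8–C8a, C8a–C4a and C6–C7 into 3-(triisopropylsilyloxy)cyclobut-2-en-1-one A7 and the ynol ether 1-methoxy-5-methylhex-4-en-1-yne A8. In a Danheiser benzannulation, heating opens A7 to a ketene that adds to A8; 4π opening, 6π closure and tautomerisation would give 3-methoxy-2-(3-methylbut-2-enyl)-5-(triisopropylsilyloxy)phenol A9.
- Merits: one step delivers ring A with the prenyl group and all three oxygens differentiated. The free hydroxyl of A9 has only one open ortho carbon, so a pyran annulation can only go to C4a, and the acyl group then has only C6 left. In regiochemical certainty this is the best of the four plans.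
- Weak points: neither A7 nor A8 is a commercial compound, and both are sensitive and need several steps each. A9 has a free hydroxyl next to a prenyl group, which acid would close to a chroman. The arylacetyl group must enter last, at a carbon flanked by a methoxy and a bulky silyloxy group, on a molecule that already holds both olefins. That excludes the Lewis-acid acylation used for 3 and forces a longer halogenation–metalation–acylation sequence.
- Comparison: the adopted plan is less secure on regiochemistry, since steps 1 and 4 both depend on a preference and not on a blocked position. It sets against that purchased starting materials, a ketone that is formed first and used as a control element, and seven steps; the benzannulation road would probably need about twice as many once A7 and A8 are counted.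

Key step: step 4

## Route

Remark on the chemistry: 14 has no stereocentre; compounds 1, 2, 4 and 12 are taken as purchased; chromene numbering is used for 10 to 14.

Step 1
Reactants: 1 5-methoxybenzene-1,3-diol (5-methoxyresorcinol); 2 2-(4-hydroxyphenyl)acetic acid
Product: 3 1-(2,4-dihydroxy-6-methoxyphenyl)-2-(4-hydroxyphenyl)ethanone
Conditions: BF3·OEt2 (as solvent), 85 °C; then aq NaOAc
Reagents that add atoms: none
Why: Friedel–Crafts acylation of an electron-rich phenol by a free arylacetic acid in BF3·OEt2 is the standard entry to polyhydroxydeoxybenzoins and tolerates the unprotected phenol of the acid. Attack para to one hydroxyl (two equivalent sites) should outweigh attack at the single carbon between the hydroxyls, and the minor 2,6-dihydroxy-4-methoxy isomer should be separable by chromatography or crystallisation.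

Step 2
Reactants: 3 1-(2,4-dihydroxy-6-methoxyphenyl)-2-(4-hydroxyphenyl)ethanone; 4 3-chloro-3-methylbut-1-yne
Product: 5 1-[2-hydroxy-6-methoxy-4-(2-methylbut-3-yn-2-yloxy)phenyl]-2-(4-hydroxyphenyl)ethanone
Conditions: K2CO3 (1.1 equiv), KI (cat.), copper iodide CuI (cat.), acetone, 55 °C, argon
Reagents that add atoms: none
Why: Copper-assisted O-propargylation of a phenoxide with a tertiary propargylic chloride is the usual preparation of aryl 1,1-dimethylpropargyl ethers. The hydroxyl para to the ketone is the most acidic, the ortho hydroxyl is held in the chelate and the ring B phenol stays largely protonated with one equivalent of carbonate, so the mono-ether at the para oxygen is expected.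

Step 3
Reactants: 5 1-[2-hydroxy-6-methoxy-4-(2-methylbut-3-yn-2-yloxy)phenyl]-2-(4-hydroxyphenyl)ethanone
Product: 6 2-[4-(tert-butyldimethylsilyloxy)phenyl]-1-[2-hydroxy-6-methoxy-4-(2-methylbut-3-yn-2-yloxy)phenyl]ethanone
Conditions: TBSCl, imidazole, DMF, 0 °C to rt
Reagents that add atoms: tert-butyldimethylsilyl chloride (TBSCl), CC(C)(C)[Si](C)(C)Cl
Why: Silylation of a phenol with TBSCl and imidazole; the hydrogen-bonded hydroxyl ortho to the ketone is unreactive under these conditions, so only the ring B phenol is capped. This keeps ring B out of the later iodination.

Step 4
Reactants: 6 2-[4-(tert-butyldimethylsilyloxy)phenyl]-1-[2-hydroxy-6-methoxy-4-(2-methylbut-3-yn-2-yloxy)phenyl]ethanone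
Product: 10 2-[4-(tert-butyldimethylsilyloxy)phenyl]-1-(5-hydroxy-7-methoxy-2,2-dimethyl-2H-chromen-6-yl)ethanone, via allenyl cyclohexadienone 7 (not isolated), via ortho-allenylphenol 8 (not isolated), via ortho-quinone methide 9 (not isolated)
Conditions: N,N-diethylaniline, 190 °C, argon
Reagents that add atoms: none
Why: This is an aromatic propargyl Claisen rearrangement: the [3,3] shift joins the alkyne terminus to the ring carbon between the chelated hydroxyl and the ether oxygen and gives allenyl dienone 7, which enolises to allenylphenol 8. A 1,5-hydrogen shift from the phenolic oxygen to the central allene carbon gives the Z-configured ortho-quinone methide 9, and a thermal disrotatory oxa-6π electrocyclisation re-forms the bond from oxygen to the dimethyl-bearing carbon and closes the six-membered pyran ring. The closest known reaction type is the thermal conversion of aryl 1,1-dimethylpropargyl ethers of ortho-hydroxyaryl ketones into 2,2-dimethyl-2H-chromenes. No stereocentre is created, since C2 carries two methyl groups and the stereocentre of 7 is lost on enolisation. The selectivity needed is between the two ring carbons ortho to the ether oxygen; the hydrogen bond between hydroxyl and ketone favours the Kekulé structure with a double bond between the ether-bearing carbon and the carbon next to the chelated hydroxyl, so the shift should go there, and the methoxy group on the other side adds a steric bias. Heating without base or metal keeps the allenylphenol on the pyran path (base would divert it to a benzofuran), the gem-dimethyl group lowers the barrier of the sigmatropic step, and the silyl ether, the ketone and the chelated hydroxyl are inert at this temperature.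

Step 5
Reactants: 10 2-[4-(tert-butyldimethylsilyloxy)phenyl]-1-(5-hydroxy-7-methoxy-2,2-dimethyl-2H-chromen-6-yl)ethanone
Product: 11 2-[4-(tert-butyldimethylsilyloxy)phenyl]-1-(5-hydroxy-8-iodo-7-methoxy-2,2-dimethyl-2H-chromen-6-yl)ethanone
Conditions: NIS (1.05 equiv), dry MeCN, 0 °C to rt, dark
Reagents that add atoms: N-iodosuccinimide (NIS), O=C1CCC(=O)N1I
Why: Electrophilic aromatic iodination of an activated phenol with NIS; C8 is the only unsubstituted carbon of ring A, is para to the hydroxyl and ortho to two ether oxygens, and should react well before the silyloxy-substituted ring B. In a dry aprotic solvent without added acid, iodonium formation at the chromene double bond is reversible and has no nucleophile to trap it, whereas substitution at C8 is made irreversible by proton loss.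

Step 6
Reactants: 11 2-[4-(tert-butyldimethylsilyloxy)phenyl]-1-(5-hydroxy-8-iodo-7-methoxy-2,2-dimethyl-2H-chromen-6-yl)ethanone; 12 tributyl(3-methylbut-2-en-1-yl)stannane
Product: 13 2-[4-(tert-butyldimethylsilyloxy)phenyl]-1-[5-hydroxy-7-methoxy-2,2-dimethyl-8-(3-methylbut-2-en-1-yl)-2H-chromen-6-yl]ethanone
Conditions: Pd(PPh3)4 (cat.), DMF, 90 °C, argon
Reagents that add atoms: none
Why: Migita–Kosugi–Stille coupling of an aryl iodide with a prenylstannane on zerovalent palladium runs without base, so the aryl silyl ether, the chelated phenol and the enolisable ketone are untouched. Reductive elimination through the less hindered primary end of the allylpalladium intermediate should give the linear 3-methylbut-2-enyl group.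

Step 7
Reactants: 13 2-[4-(tert-butyldimethylsilyloxy)phenyl]-1-[5-hydroxy-7-methoxy-2,2-dimethyl-8-(3-methylbut-2-en-1-yl)-2H-chromen-6-yl]ethanone
Product: 14 1-[5-hydroxy-7-methoxy-2,2-dimethyl-8-(3-methylbut-2-en-1-yl)-2H-chromen-6-yl]-2-(4-hydroxyphenyl)ethanone
Conditions: TBAF, AcOH (1:1), THF, 0 °C
Reagents that add atoms: none
Why: Fluoride cleavage of an aryl tert-butyldimethylsilyl ether; buffering with acetic acid keeps the medium near neutral, so the benzylic methylene and the two olefins see neither base nor strong acid.

## Compound list

1 | 5-methoxybenzene-1,3-diol (5-methoxyresorcinol) | COc1cc(O)cc(O)c1 | starting material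
2 | 2-(4-hydroxyphenyl)acetic acid | OC(=O)Cc1ccc(O)cc1 | starting material
3 | 1-(2,4-dihydroxy-6-methoxyphenyl)-2-(4-hydroxyphenyl)ethanone | COc1cc(O)cc(O)c1C(=O)Cc1ccc(O)cc1 | intermediate
4 | 3-chloro-3-methylbut-1-yne | CC(C)(Cl)C#C | starting material
5 | 1-[2-hydroxy-6-methoxy-4-(2-methylbut-3-yn-2-yloxy)phenyl]-2-(4-hydroxyphenyl)ethanone | COc1cc(OC(C)(C)C#C)cc(O)c1C(=O)Cc1ccc(O)cc1 | intermediate
6 | 2-[4-(tert-butyldimethylsilyloxy)phenyl]-1-[2-hydroxy-6-methoxy-4-(2-methylbut-3-yn-2-yloxy)phenyl]ethanone | COc1cc(OC(C)(C)C#C)cc(O)c1C(=O)Cc1ccc(O[Si](C)(C)C(C)(C)C)cc1 | intermediate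
7 | 4-{[4-(tert-butyldimethylsilyloxy)phenyl]acetyl}-5-hydroxy-3-methoxy-6-(3-methylbuta-1,2-dien-1-yl)cyclohexa-2,4-dien-1-one (racemic at C6, not isolated) | COC1=CC(=O)C(C=C=C(C)C)C(O)=C1C(=O)Cc1ccc(O[Si](C)(C)C(C)(C)C)cc1 | intermediate
8 | 2-[4-(tert-butyldimethylsilyloxy)phenyl]-1-[2,4-dihydroxy-6-methoxy-3-(3-methylbuta-1,2-dien-1-yl)phenyl]ethanone (not isolated) | COc1cc(O)c(C=C=C(C)C)c(O)c1C(=O)Cc1ccc(O[Si](C)(C)C(C)(C)C)cc1 | intermediate
9 | (6Z)-4-{[4-(tert-butyldimethylsilyloxy)phenyl]acetyl}-5-hydroxy-3-methoxy-6-(3-methylbut-2-en-1-ylidene)cyclohexa-2,4-dien-1-one (not isolated) | COC1=CC(=O)/C(=C\C=C(C)C)C(O)=C1C(=O)Cc1ccc(O[Si](C)(C)C(C)(C)C)cc1 | intermediate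
10 | 2-[4-(tert-butyldimethylsilyloxy)phenyl]-1-(5-hydroxy-7-methoxy-2,2-dimethyl-2H-chromen-6-yl)ethanone | COc1cc2OC(C)(C)C=Cc2c(O)c1C(=O)Cc1ccc(O[Si](C)(C)C(C)(C)C)cc1 | intermediate
11 | 2-[4-(tert-butyldimethylsilyloxy)phenyl]-1-(5-hydroxy-8-iodo-7-methoxy-2,2-dimethyl-2H-chromen-6-yl)ethanone | COc1c(I)c2OC(C)(C)C=Cc2c(O)c1C(=O)Cc1ccc(O[Si](C)(C)C(C)(C)C)cc1 | intermediate
12 | tributyl(3-methylbut-2-en-1-yl)stannane | CCCC[Sn](CCCC)(CCCC)CC=C(C)C | starting material
13 | 2-[4-(tert-butyldimethylsilyloxy)phenyl]-1-[5-hydroxy-7-methoxy-2,2-dimethyl-8-(3-methylbut-2-en-1-yl)-2H-chromen-6-yl]ethanone | COc1c(CC=C(C)C)c2OC(C)(C)C=Cc2c(O)c1C(=O)Cc1ccc(O[Si](C)(C)C(C)(C)C)cc1 | intermediate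
14 | 1-[5-hydroxy-7-methoxy-2,2-dimethyl-8-(3-methylbut-2-en-1-yl)-2H-chromen-6-yl]-2-(4-hydroxyphenyl)ethanone | COc1c(CC=C(C)C)c2c(c(O)c1C(=O)Cc1ccc(O)cc1)C=CC(C)(C)O2 | target

## Step count and least certain steps

Total step count: 7. Longest linear sequence: 7 steps (1, 3, 5, 6, 10, 11, 13, 14); compounds 2, 4 and 12 enter as purchased partners.

**Step 4 (key step).** The propargyl unit may migrate in part to the methoxy-flanked carbon, because the hydrogen bond creates a preference and not a block. The tertiary propargyl group may also be lost by thermal elimination before it rearranges, since the para-acyl aryloxide is a good leaving group. Fallback, from 3 to 10: condensation of 3 with 3-methylbut-2-enal over Ca(OH)2 in methanol should attack the carbon between the two free hydroxyls, the most nucleophilic one, and proceed by dehydration and oxa-6π closure to 1-(5-hydroxy-7-methoxy-2,2-dimethyl-2H-chromen-6-yl)-2-(4-hydroxyphenyl)ethanone F1. Silylation of the ring B phenol of F1 with TBSCl and imidazole rejoins the route at 10. This forms the same two pyran bonds by an intermolecular route whose site selectivity rests on carbon nucleophilicity instead of bond fixation.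

**Step 5.** The iodonium source may attack the electron-rich chromene double bond, which is conjugated to a trioxygenated ring, or the enol of the ketone, in competition with substitution at C8. Fallback, from 10 to 13, bypassing both halogenation and cross-coupling: Mitsunobu etherification of the C5 hydroxyl of 10 with 3-methylbut-2-en-1-ol (PPh3, DIAD) gives 2-[4-(tert-butyldimethylsilyloxy)phenyl]-1-[7-methoxy-2,2-dimethyl-5-(3-methylbut-2-en-1-yloxy)-2H-chromen-6-yl]ethanone F2. A para-Claisen rearrangement (Claisen then Cope shift), promoted by Eu(fod)3 or by heat alone, should move the prenyl group to C8, because both ortho carbons are substituted and the dienone can only relay the group onward. This gives 13.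

**Step 6.** The prenyl group may be transferred through its tertiary end to give the 1,1-dimethylallyl isomer. Oxidative addition and transmetalation at the doubly ortho-substituted iodide may also be slow enough for protodeiodination to compete. Fallback, from 11 to 13: Stille coupling of 11 with allyltributylstannane, which has no such regiochemical ambiguity, gives 2-[4-(tert-butyldimethylsilyloxy)phenyl]-1-[5-hydroxy-7-methoxy-2,2-dimethyl-8-(prop-2-en-1-yl)-2H-chromen-6-yl]ethanone F3. Olefin cross-metathesis of F3 with excess 2-methylbut-2-ene and the second-generation Grubbs catalyst converts the allyl into the prenyl group and gives 13; the hindered cyclic chromene olefin should not take part.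

**Step 1.** Acylation at the carbon between the two hydroxyls may compete with the desired site and lower the supply of 3. Fallback, from 2 to 6, using a symmetric ring so that the acylation site is not in question:
- Acylation of benzene-1,3,5-triol F4 (phloroglucinol, purchased) with 2 in BF3·OEt2 gives 2-(4-hydroxyphenyl)-1-(2,4,6-trihydroxyphenyl)ethanone F5.
- Etherification of the most acidic, para hydroxyl with 4 (K2CO3, KI, CuI) gives 1-[2,6-dihydroxy-4-(2-methylbut-3-yn-2-yloxy)phenyl]-2-(4-hydroxyphenyl)ethanone F6.
- Silylation of the ring B phenol gives 2-[4-(tert-butyldimethylsilyloxy)phenyl]-1-[2,6-dihydroxy-4-(2-methylbut-3-yn-2-yloxy)phenyl]ethanone F7.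
- Monomethylation of one of the two equivalent ortho hydroxyls with one equivalent of dimethyl sulfate and K2CO3 in acetone gives 6; the remaining hydroxyl is then deactivated by chelation.

**Step 2.** A second etherification at the ring B phenol may occur, or conversion may stall because the tertiary chloride is consumed by elimination. Fallback, from 3 to 6, with the protection order reversed:
- Silylation of both unchelated phenols of 3 gives 1-[4-(tert-butyldimethylsilyloxy)-2-hydroxy-6-methoxyphenyl]-2-[4-(tert-butyldimethylsilyloxy)phenyl]ethanone F8.
- Brief treatment with K2CO3 in methanol at 0 °C should cleave only the silyl ether para to the ketone, whose aryloxide is much the better leaving group, and give 2-[4-(tert-butyldimethylsilyloxy)phenyl]-1-(2,4-dihydroxy-6-methoxyphenyl)ethanone F9.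
- Propargylation of the single free unchelated hydroxyl of F9 with 4 (CuCl2 cat., DBU, MeCN, 0 °C) gives 6.

## Further compounds

F1 | step 4 | 1-(5-hydroxy-7-methoxy-2,2-dimethyl-2H-chromen-6-yl)-2-(4-hydroxyphenyl)ethanone | COc1cc2OC(C)(C)C=Cc2c(O)c1C(=O)Cc1ccc(O)cc1
F2 | step 5 | 2-[4-(tert-butyldimethylsilyloxy)phenyl]-1-[7-methoxy-2,2-dimethyl-5-(3-methylbut-2-en-1-yloxy)-2H-chromen-6-yl]ethanone | COc1cc2OC(C)(C)C=Cc2c(OCC=C(C)C)c1C(=O)Cc1ccc(O[Si](C)(C)C(C)(C)C)cc1
F3 | step 6 | 2-[4-(tert-butyldimethylsilyloxy)phenyl]-1-[5-hydroxy-7-methoxy-2,2-dimethyl-8-(prop-2-en-1-yl)-2H-chromen-6-yl]ethanone | COc1c(CC=C)c2OC(C)(C)C=Cc2c(O)c1C(=O)Cc1ccc(O[Si](C)(C)C(C)(C)C)cc1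
F4 | step 1 | benzene-1,3,5-triol (phloroglucinol, purchased) | Oc1cc(O)cc(O)c1
F5 | step 1 | 2-(4-hydroxyphenyl)-1-(2,4,6-trihydroxyphenyl)ethanone | Oc1ccc(CC(=O)c2c(O)cc(O)cc2O)cc1
F6 | step 1 | 1-[2,6-dihydroxy-4-(2-methylbut-3-yn-2-yloxy)phenyl]-2-(4-hydroxyphenyl)ethanone | C#CC(C)(C)Oc1cc(O)c(C(=O)Cc2ccc(O)cc2)c(O)c1
F7 | step 1 | 2-[4-(tert-butyldimethylsilyloxy)phenyl]-1-[2,6-dihydroxy-4-(2-methylbut-3-yn-2-yloxy)phenyl]ethanone | C#CC(C)(C)Oc1cc(O)c(C(=O)Cc2ccc(O[Si](C)(C)C(C)(C)C)cc2)c(O)c1
F8 | step 2 | 1-[4-(tert-butyldimethylsilyloxy)-2-hydroxy-6-methoxyphenyl]-2-[4-(tert-butyldimethylsilyloxy)phenyl]ethanone | COc1cc(O[Si](C)(C)C(C)(C)C)cc(O)c1C(=O)Cc1ccc(O[Si](C)(C)C(C)(C)C)cc1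
F9 | step 2 | 2-[4-(tert-butyldimethylsilyloxy)phenyl]-1-(2,4-dihydroxy-6-methoxyphenyl)ethanone | COc1cc(O)cc(O)c1C(=O)Cc1ccc(O[Si](C)(C)C(C)(C)C)cc1
A1 | alternative 1 | 6-methylhept-5-en-2-one | CC(=O)CCC=C(C)C
A2 | alternative 1 | propanedioyl dichloride (malonyl dichloride) | O=C(Cl)CC(Cl)=O
A3 | alternative 1 | 2-(3-methylbut-2-en-1-yl)benzene-1,3,5-triol | CC(C)=CCc1c(O)cc(O)cc1O
A4 | alternative 2 | 2,6-dihydroxy-4-methoxybenzaldehyde | COc1cc(O)c(C=O)c(O)c1
A5 | alternative 2 | (2-methylprop-1-en-1-yl)boronic acid | CC(C)=CB(O)O
A6 | alternative 2 | 7-methoxy-2,2-dimethyl-2H-chromen-5-ol | COc1cc(O)c2C=CC(C)(C)Oc2c1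
A7 | alternative 3 | 3-(triisopropylsilyloxy)cyclobut-2-en-1-one | O=C1CC(O[Si](C(C)C)(C(C)C)C(C)C)=C1
A8 | alternative 3 | 1-methoxy-5-methylhex-4-en-1-yne | COC#CCC=C(C)C
A9 | alternative 3 | 3-methoxy-2-(3-methylbut-2-en-1-yl)-5-(triisopropylsilyloxy)phenol | COc1cc(O[Si](C(C)C)(C(C)C)C(C)C)cc(O)c1CC=C(C)C
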